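The chromanone carbocycle (ring C4a–C5–C6–C7–C8–C8a) is cut at C7–C8, C4a–C8a and C6–C7. This ring is a cyclohexa-2,4-dienone with oxygen on C5, C7 and C8a and a quaternary C6. That is the substitution left behind when a vinylketene joins an ynol ether and the product closes by a 6π reaction. One thermal operation joins a 4,4-dialkyl-3-ethoxycyclobutenone (prenyl and the verbenone-derived cyclobutylmethyl group on C4) to an enantiopure silyl ynol ether. The ynol ether carries the 1-phenylpropyl arm, with its carboxyl carbon masked as a dimethyl acetal. The step builds the ring, places the arm on C8 and creates C6, whose two carbon groups forbid aromatisation. It also leaves O5 (ethyl) and O8a (silyl) distinguishable for pyranone closure.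

Key step: step 12

Remarks
- Chromanone numbering (O1, C2, C3, C4, C4a, C5–C8, C8a) is used for the six-membered carbocycle from the key step onwards, even before the pyranone exists.
- Re-derived descriptors of the target are 2R, 3R (trans), 6R, benzylic S and cyclobutane 1R,3S (cis). (1S,5S)-Verbenone maps onto this cyclobutane. The benzylic descriptor reads S with a silylalkyne, ynol ether or ring carbon attached and R in the terminal alkyne; only the CIP rank changes, not the geometry.
- Assumption: in step 8 the ligand antipode is the one that gives the (S)-aldehyde. (S)-DTBM-SEGPHOS is written and is exchanged for its enantiomer if the sense of induction is opposite.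
- Design of the arm: it stays at the aldehyde level as a dimethyl acetal until the pyranone is closed. An ester CH2 would be deprotonated in the ynolate step and long before C4a–H.
- Design of the C4a–C4 bond: a C5-alkoxy enol is not nucleophilic at C4a, so this bond is made from a C4a carbanion.
- Design of C2 and C3: closure of an achiral tigloyl group would leave both centres uncontrolled, so both come in with an aldol-derived chain.
- In systematic numbering the [2+2] adduct of the key step is a 4-alkenylcyclobut-2-enone.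

Step 1
Reactants: 1 (1S,5S)-(−)-verbenone
Product: 2 (1S,3R)-3-acetyl-2,2-dimethylcyclobutane-1-carboxylic acid (cis-pinononic acid)
Conditions: RuCl3·xH2O (2 mol %), NaIO4 (4.1 equiv), EtOAc/MeCN/H2O, 23 °C
Reagents that add atoms: sodium periodate, [Na+].[O-]I(=O)(=O)=O
Why: Ruthenium tetroxide cleavage of the enone C=C (oxidative alkene cleavage, the former C3 leaving as CO2) does not touch the two ring stereocentres, so the cis-cyclobutane of 1 is carried into 2.

Step 2
Reactants: 2 cis-pinononic acid
Product: 3 (1S,3S)-2,2-dimethyl-3-(prop-1-en-2-yl)cyclobutane-1-carboxylic acid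
Conditions: Ph3PCH3Br (2.6 equiv), KOt-Bu (2.5 equiv), THF, 0 → 23 °C; then 1 M HCl
Reagents that add atoms: methyltriphenylphosphonium bromide, C[P+](c1ccccc1)(c1ccccc1)c1ccccc1.[Br-]
Why: Wittig methylenation of the methyl ketone is run on the potassium carboxylate, which shields the carboxyl α-position, and the non-stabilised ylide should add faster than it enolises the ketone, so the cis relationship is kept.

Step 3
Reactants: 3 isopropenyl acid
Product: 4 [(1S,3S)-2,2-dimethyl-3-(prop-1-en-2-yl)cyclobutyl]methanol
Conditions: LiAlH4, Et2O, 0 → 23 °C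
Reagents that add atoms: none
Why: Hydride reduction of the acid gives the primary alcohol, and the 1,1-disubstituted alkene and both stereocentres are inert to LiAlH4.

Step 4
Reactants: 4 cyclobutylmethanol
Product: 5 (1S,3S)-1-(iodomethyl)-2,2-dimethyl-3-(prop-1-en-2-yl)cyclobutane
Conditions: I2, PPh3, imidazole, CH2Cl2, 0 → 23 °C
Reagents that add atoms: iodine, II
Why: Appel iodination is an SN2 displacement at the primary carbon under neutral conditions that spare the alkene and the ring centres.

Step 5
Reactants: 6 acetic acid; 7 prenyl bromide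
Product: 8 5-methylhex-4-enoic acid
Conditions: LDA (2.1 equiv), THF/DMPU, 0 °C; then 7, 0 → 23 °C
Reagents that add atoms: none
Why: Alkylation of a carboxylic acid dianion (dilithioacetate) with a reactive primary allylic bromide proceeds by SN2 at the CH2 terminus.

Step 6
Reactants: 8 5-methylhex-4-enoic acid; 5 iodide
Product: 9 2-{[(1R,3S)-2,2-dimethyl-3-(prop-1-en-2-yl)cyclobutyl]methyl}-5-methylhex-4-enoic acid (both C2 epimers)
Conditions: LDA (2.2 equiv), THF, 0 → 23 °C; DMPU, 5, 23 → 40 °C
Reagents that add atoms: none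
Why: α-Alkylation of the acid dianion with the primary iodide should work because DMPU offsets the β-branching, and the new α-centre forms as a mixture that is erased in step 7.

Step 7
Reactants: 9 dialkylacetic acid; 10 ethoxyacetylene
Product: 13 3-ethoxy-4-(3-methylbut-2-en-1-yl)-4-{[(1R,3S)-2,2-dimethyl-3-(prop-1-en-2-yl)cyclobutyl]methyl}cyclobut-2-en-1-one (both C4 epimers), via acid chloride 11 (not isolated), via dialkylketene 12 (not isolated)
Conditions: (COCl)2, DMF (cat.), CH2Cl2, 0 → 23 °C, concentrate; 10 (2 equiv), Et3N (1.5 equiv), MeCN, sealed tube, 60 °C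
Reagents that add atoms: none
Why: Dehydrochlorination gives the dialkylketene, which undergoes the known regioselective ketene–alkoxyalkyne [2+2] cycloaddition (ketene carbonyl carbon to the terminal alkyne carbon), and the C4 epimers need no separation because C4 is planarised in step 12.

Step 8
Reactants: 14 (E)-cinnamaldehyde; 15 (triisopropylsilyl)acetylene
Product: 16 (3S)-3-phenyl-5-(triisopropylsilyl)pent-4-ynal
Conditions: [Rh(OAc)(C2H4)2]2 (2.5 mol %), (S)-DTBM-SEGPHOS (6 mol %), MeOH, 40 °C
Reagents that add atoms: none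
Why: In this rhodium-catalysed asymmetric conjugate alkynylation of an enal the bulky silyl group suppresses alkyne dimerisation and the chiral bisphosphine fixes the enal face that inserts into the alkynyl–rhodium bond, which sets the benzylic centre.

Step 9
Reactants: 16 alkynyl aldehyde
Product: 17 [(3S)-5,5-dimethoxy-3-phenylpent-1-yn-1-yl]triisopropylsilane
Conditions: HC(OMe)3, PPTS (cat.), MeOH, 23 °C
Reagents that add atoms: trimethyl orthoformate, COC(OC)OC
Why: Acid-catalysed acetalisation with the orthoformate as water scavenger removes every enolisable C–H from the arm before the strongly basic steps 11 and 17.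

Step 10
Reactants: 17 silylalkyne acetal
Product: 18 [(3R)-5,5-dimethoxypent-1-yn-3-yl]benzene
Conditions: TBAF (1.1 equiv), THF, 0 °C
Reagents that add atoms: none
Why: Fluoride protodesilylation of the alkynylsilane at 0 °C is mild enough to leave the propargylic benzylic C–H alone.

Step 11
Reactants: 18 terminal alkyne
Product: 21 {[(3S)-5,5-dimethoxy-3-phenylpent-1-yn-1-yl]oxy}triisopropylsilane, via lithium acetylide 19 (not isolated), via lithium ynolate 20 (not isolated)
Conditions: n-BuLi, THF, −78 °C; LiOOt-Bu (from t-BuOOH and LiHMDS), −78 → 0 °C; TIPSCl, −78 → 0 °C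
Reagents that add atoms: tert-butyl hydroperoxide, CC(C)(C)OO; chlorotriisopropylsilane, CC(C)[Si](Cl)(C(C)C)C(C)C
Why: Oxidation of a lithium acetylide with lithium tert-butyl peroxide gives the ynolate, which a bulky silyl chloride traps on oxygen rather than carbon, and the stereocentre takes no part.

Step 12
Reactants: 13 cyclobutenone; 21 silyl ynol ether
Product: 25 (6R)-6-{[(1R,3S)-2,2-dimethyl-3-(prop-1-en-2-yl)cyclobutyl]methyl}-2-[(1S)-3,3-dimethoxy-1-phenylpropyl]-5-ethoxy-6-(3-methylbut-2-en-1-yl)-3-[(triisopropylsilyl)oxy]cyclohexa-2,4-dien-1-one, via vinylketene 22 (not isolated), via 4-alkenylcyclobutenone 23 (not isolated), via dienylketene 24 (not isolated)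
Conditions: 21 (1.5 equiv), BHT (cat.), PhMe (0.5 M), 110 °C, sealed tube, argon; Et3N-deactivated silica
Reagents that add atoms: none
Why: Proposed new method: heating should open 13 by conrotatory 4π cleavage of its C1–C4 bond to vinylketene 22; the ketene carbonyl carbon (future C7) is attacked by the nucleophilic, arm-bearing carbon of 21, and the [2+2] addition (C7–C8 and C4a–C8a) gives 23, which opens again to dienylketene 24. The single new ring, the carbocycle, is closed by a thermal disrotatory 6π electrocyclisation that bonds the dialkyl terminus C6 to the ketene carbon C7. The closest known reaction type is the Danheiser benzannulation of cyclobutenones with silyloxyalkynes; what is new is a fully substituted terminus, so the 2,4-dienone cannot enolise to a phenol and is the end point. Regiochemistry (arm on C8, OTIPS on C8a, OEt on C5) is fixed by the polarity of ketene and ynol ether, and bimolecular capture of 22 is favoured over its [1,5]-H shift and over addition to its own prenyl alkene by excess 21 at high concentration and by the reversibility of the first opening. C6 is the only new stereocentre; its sense depends on both the C5=C6 geometry of 24 and the helical sense of closure, which the remote centres do not govern, so both epimers are expected, (6R)-25 is taken by chromatography and the other epimer can be re-equilibrated through 24 by Barton–Quinkert photolysis. The bath is held at 110 °C because a 6-prenyl dienone can lose its quaternary centre by Cope or retro-Claisen shifts at higher temperature.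

Step 13
Reactants: 26 (R)-4-benzyl-3-propionyl-1,3-oxazolidin-2-one; 27 acetaldehyde
Product: 28 (R)-4-benzyl-3-[(2R,3S)-3-hydroxy-2-methylbutanoyl]-1,3-oxazolidin-2-one
Conditions: n-Bu2BOTf, Et3N, CH2Cl2, −78 → 0 °C; 27, −78 → 0 °C; pH 7 buffer, MeOH, H2O2
Reagents that add atoms: none
Why: In the Evans syn-aldol reaction the Z-boron enolate reacts through a chair transition state on the face opposite the benzyl group, which sets the future C3 and the carbinol centre that becomes C2 after inversion.

Step 14
Reactants: 28 syn-aldol imide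
Product: 29 (2R,3S)-3-hydroxy-N-methoxy-N,2-dimethylbutanamide
Conditions: MeONHMe·HCl, AlMe3, THF, 0 → 23 °C
Reagents that add atoms: N,O-dimethylhydroxylamine hydrochloride, CNOC.Cl
Why: Aluminium-amide transamination of the imide to the Weinreb amide, assisted by the free β-hydroxyl, releases the auxiliary without epimerisation.

Step 15
Reactants: 29 hydroxy Weinreb amide
Product: 30 (2R,3S)-N-methoxy-N,2-dimethyl-3-[(triethylsilyl)oxy]butanamide
Conditions: TESCl, imidazole, DMF, 0 → 23 °C
Reagents that add atoms: chlorotriethylsilane, CC[Si](Cl)(CC)CC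
Why: Standard silylation of the secondary alcohol installs a group that can leave in one operation together with the enol silyl ether in step 19.

Step 16
Reactants: 30 silyl ether Weinreb amide
Product: 31 (2R,3S)-2-methyl-3-[(triethylsilyl)oxy]butanal
Conditions: DIBAL-H, THF, −78 °C; Rochelle salt; used at once
Reagents that add atoms: none
Why: Hydride reduction of a Weinreb amide stops at the chelated hemiaminal, so the aldehyde is released only on work-up and its α-centre is not exposed to base.

Step 17
Reactants: 25 dienone; 31 aldehyde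
Product: 33 C4a-[1-hydroxy-2-methyl-3-(triethylsilyloxy)butyl] derivative of 25 (C2 and C3 as in 31; both C4 carbinol epimers), via C4a-lithio dienone 32 (not isolated)
Conditions: LiTMP (from TMPH and n-BuLi, 1.3 equiv), THF, −78 °C; 31 (1.6 equiv), −78 °C; AcOH/THF quench at −78 °C
Reagents that add atoms: none
Why: Directed vinylic lithiation removes the one acidic sp2 C–H, flanked by the oxygen-bearing carbons C5 and C8a (as practised on cyclic vinylogous esters without enolisable positions), 1,2-addition to the aldehyde follows, and the new carbinol centre is a mixture that is removed in step 18.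

Step 18
Reactants: 33 carbinol
Product: 34 C4a-[(2R,3S)-2-methyl-3-(triethylsilyloxy)butanoyl] derivative of 25
Conditions: Dess–Martin periodinane, NaHCO3, CH2Cl2, 0 → 23 °C
Reagents that add atoms: none
Why: Buffered Dess–Martin oxidation turns the secondary carbinol into the C4 ketone without acid or base strong enough to touch C3, the enol ethers or the alkenes.

Step 19
Reactants: 34 bis-silyl ketone
Product: 35 C8a-enol of the 5-O-ethyl C4a-[(2R,3S)-3-hydroxy-2-methylbutanoyl] dienone
Conditions: HF·pyridine, pyridine, THF, 0 °C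
Reagents that add atoms: none
Why: Fluoride cleavage of both silyl ethers under buffered, weakly acidic conditions avoids retro-aldol and β-elimination and leaves the acetal and the ethyl enol ether in place.

Step 20
Reactants: 35 enol alcohol
Product: 36 (2R,3R,6R)-6-{[(1R,3S)-2,2-dimethyl-3-(prop-1-en-2-yl)cyclobutyl]methyl}-8-[(1S)-3,3-dimethoxy-1-phenylpropyl]-5-ethoxy-2,3-dimethyl-6-(3-methylbut-2-en-1-yl)-2,3-dihydro-4H-chromene-4,7(6H)-dione
Conditions: PPh3, DIAD, PhMe, 0 → 23 °C
Reagents that add atoms: none
Why: In this intramolecular Mitsunobu etherification of a vinylogous acid only O8a is free and within reach (O5 is ethylated), and SN2 attack on the activated carbinol inverts it to 2R, which gives the trans-2,3-dimethylpyranone with C3 untouched.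

Step 21
Reactants: 36 chromanone acetal
Product: 37 (3S)-3-[5-O-ethyl chromanone-8-yl]-3-phenylpropanal (ring as in 36)
Conditions: PPTS (0.2 equiv), acetone/H2O 9:1, 40 °C
Reagents that add atoms: water, O
Why: Mild acid hydrolysis cleaves the aliphatic dimethyl acetal well before water can reach the hindered C5 of the vinylogous ester, and the alkenes tolerate PPTS.

Step 22
Reactants: 37 aldehyde
Product: 38 (3S)-3-[5-O-ethyl chromanone-8-yl]-3-phenylpropanoic acid (ring as in 36)
Conditions: NaClO2, NaH2PO4, 2-methyl-2-butene (large excess), t-BuOH/H2O, 0 → 23 °C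
Reagents that add atoms: sodium chlorite, [Na+].[O-]Cl=O
Why: Pinnick oxidation is run while O5 is still ethylated, so no oxidisable free enol is present, and the scavenger protects the prenyl and isopropenyl groups from hypochlorous acid.

Step 23
Reactants: 38 ethyl ether acid
Product: 39 (3S)-3-[(2R,3R,6R)-6-{[(1R,3S)-2,2-dimethyl-3-(prop-1-en-2-yl)cyclobutyl]methyl}-5-hydroxy-2,3-dimethyl-6-(3-methylbut-2-en-1-yl)-4,7-dioxo-3,4,6,7-tetrahydro-2H-chromen-8-yl]-3-phenylpropanoic acid (target)
Conditions: 1 M aq HCl, THF, 23 → 40 °C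
Reagents that add atoms: water, O
Why: Acid hydrolysis (addition–elimination at C5) of a β-ethoxy enone activated by the C4 acyl group frees the chelated C5 enol, dilute aqueous acid spares the alkenes, and C3 already has the thermodynamically preferred trans arrangement.

Compound list
1 | (1S,5S)-(−)-verbenone | CC1=CC(=O)[C@H]2C[C@@H]1C2(C)C | starting material
2 | (1S,3R)-3-acetyl-2,2-dimethylcyclobutane-1-carboxylic acid | CC(=O)[C@@H]1C[C@H](C(=O)O)C1(C)C | intermediate
3 | (1S,3S)-2,2-dimethyl-3-(prop-1-en-2-yl)cyclobutane-1-carboxylic acid | C=C(C)[C@@H]1C[C@H](C(=O)O)C1(C)C | intermediate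
4 | [(1S,3S)-2,2-dimethyl-3-(prop-1-en-2-yl)cyclobutyl]methanol | C=C(C)[C@@H]1C[C@H](CO)C1(C)C | intermediate
5 | (1S,3S)-1-(iodomethyl)-2,2-dimethyl-3-(prop-1-en-2-yl)cyclobutane | C=C(C)[C@@H]1C[C@H](CI)C1(C)C | intermediate
6 | acetic acid | CC(=O)O | starting material
7 | prenyl bromide | CC(C)=CCBr | starting material
8 | 5-methylhex-4-enoic acid | CC(C)=CCCC(=O)O | intermediate
9 | 2-{[(1R,3S)-2,2-dimethyl-3-(prop-1-en-2-yl)cyclobutyl]methyl}-5-methylhex-4-enoic acid, C2 epimers | C=C(C)[C@@H]1C[C@H](CC(CC=C(C)C)C(=O)O)C1(C)C | intermediate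
10 | ethoxyacetylene | C#COCC | starting material
11 | acid chloride of 9 | C=C(C)[C@@H]1C[C@H](CC(CC=C(C)C)C(=O)Cl)C1(C)C | intermediate
12 | dialkylketene from 11 | C=C(C)[C@@H]1C[C@H](CC(CC=C(C)C)=C=O)C1(C)C | intermediate
13 | 3-ethoxy-4-prenyl-4-{[(1R,3S)-2,2-dimethyl-3-(prop-1-en-2-yl)cyclobutyl]methyl}cyclobut-2-en-1-one, C4 epimers | C=C(C)[C@@H]1C[C@H](CC2(CC=C(C)C)C(=O)C=C2OCC)C1(C)C | intermediate
14 | (E)-cinnamaldehyde | O=C/C=C/c1ccccc1 | starting material
15 | (triisopropylsilyl)acetylene | C#C[Si](C(C)C)(C(C)C)C(C)C | starting material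
16 | (3S)-3-phenyl-5-(triisopropylsilyl)pent-4-ynal | CC(C)[Si](C(C)C)(C(C)C)C#C[C@@H](CC=O)c1ccccc1 | intermediate
17 | [(3S)-5,5-dimethoxy-3-phenylpent-1-yn-1-yl]triisopropylsilane | CC(C)[Si](C(C)C)(C(C)C)C#C[C@@H](CC(OC)OC)c1ccccc1 | intermediate
18 | [(3R)-5,5-dimethoxypent-1-yn-3-yl]benzene | C#C[C@@H](CC(OC)OC)c1ccccc1 | intermediate
19 | lithium acetylide of 18 | [Li]C#C[C@@H](CC(OC)OC)c1ccccc1 | intermediate
20 | lithium ynolate | [Li]OC#C[C@@H](CC(OC)OC)c1ccccc1 | intermediate
21 | {[(3S)-5,5-dimethoxy-3-phenylpent-1-yn-1-yl]oxy}triisopropylsilane | CC(C)[Si](C(C)C)(C(C)C)OC#C[C@@H](CC(OC)OC)c1ccccc1 | intermediate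
22 | vinylketene from 13 (E/Z) | C=C(C)[C@@H]1C[C@H](CC(CC=C(C)C)=C(OCC)C=C=O)C1(C)C | intermediate
23 | 4-alkenyl-3-silyloxy-2-(arm)cyclobut-2-enone | C=C(C)[C@@H]1C[C@H](CC(CC=C(C)C)=C(OCC)C2C(=O)C([C@@H](CC(OC)OC)c3ccccc3)=C2O[Si](C(C)C)(C(C)C)C(C)C)C1(C)C | intermediate
24 | dienylketene | C=C(C)[C@@H]1C[C@H](CC(CC=C(C)C)=C(OCC)C=C(O[Si](C(C)C)(C(C)C)C(C)C)C(=C=O)[C@@H](CC(OC)OC)c2ccccc2)C1(C)C | intermediate
25 | (6R)-6,6-dialkyl-5-ethoxy-3-silyloxy-2-(arm)cyclohexa-2,4-dienone (full name in step 12) | C=C(C)[C@@H]1C[C@H](C[C@@]2(CC=C(C)C)C(=O)C([C@@H](CC(OC)OC)c3ccccc3)=C(O[Si](C(C)C)(C(C)C)C(C)C)C=C2OCC)C1(C)C | intermediate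
26 | (R)-4-benzyl-3-propionyl-1,3-oxazolidin-2-one | CCC(=O)N1[C@H](Cc2ccccc2)COC1=O | starting material
27 | acetaldehyde | CC=O | starting material
28 | (R)-4-benzyl-3-[(2R,3S)-3-hydroxy-2-methylbutanoyl]-1,3-oxazolidin-2-one | C[C@H](O)[C@@H](C)C(=O)N1[C@H](Cc2ccccc2)COC1=O | intermediate
29 | (2R,3S)-3-hydroxy-N-methoxy-N,2-dimethylbutanamide | C[C@H](O)[C@@H](C)C(=O)N(C)OC | intermediate
30 | (2R,3S)-N-methoxy-N,2-dimethyl-3-[(triethylsilyl)oxy]butanamide | C[C@H](O[Si](CC)(CC)CC)[C@@H](C)C(=O)N(C)OC | intermediate
31 | (2R,3S)-2-methyl-3-[(triethylsilyl)oxy]butanal | C[C@H](O[Si](CC)(CC)CC)[C@@H](C)C=O | intermediate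
32 | C4a-lithio derivative of 25 | C=C(C)[C@@H]1C[C@H](C[C@@]2(CC=C(C)C)C(=O)C([C@@H](CC(OC)OC)c3ccccc3)=C(O[Si](C(C)C)(C(C)C)C(C)C)C([Li])=C2OCC)C1(C)C | intermediate
33 | C4 carbinol (both epimers) | C=C(C)[C@@H]1C[C@H](C[C@@]2(CC=C(C)C)C(=O)C([C@@H](CC(OC)OC)c3ccccc3)=C(O[Si](C(C)C)(C(C)C)C(C)C)C(C(O)[C@H](C)[C@H](C)O[Si](CC)(CC)CC)=C2OCC)C1(C)C | intermediate
34 | C4 ketone, O8a-TIPS, chain O-TES | C=C(C)[C@@H]1C[C@H](C[C@@]2(CC=C(C)C)C(=O)C([C@@H](CC(OC)OC)c3ccccc3)=C(O[Si](C(C)C)(C(C)C)C(C)C)C(C(=O)[C@H](C)[C@H](C)O[Si](CC)(CC)CC)=C2OCC)C1(C)C | intermediate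
35 | C8a enol with free (S)-carbinol | C=C(C)[C@@H]1C[C@H](C[C@@]2(CC=C(C)C)C(=O)C([C@@H](CC(OC)OC)c3ccccc3)=C(O)C(C(=O)[C@H](C)[C@H](C)O)=C2OCC)C1(C)C | intermediate
36 | (2R,3R,6R)-5-ethoxychromanone acetal (full name in step 20) | C=C(C)[C@@H]1C[C@H](C[C@@]2(CC=C(C)C)C(=O)C([C@@H](CC(OC)OC)c3ccccc3)=C3O[C@H](C)[C@@H](C)C(=O)C3=C2OCC)C1(C)C | intermediate
37 | 5-ethoxychromanone aldehyde | C=C(C)[C@@H]1C[C@H](C[C@@]2(CC=C(C)C)C(=O)C([C@@H](CC=O)c3ccccc3)=C3O[C@H](C)[C@@H](C)C(=O)C3=C2OCC)C1(C)C | intermediate
38 | 5-ethoxychromanone acid | C=C(C)[C@@H]1C[C@H](C[C@@]2(CC=C(C)C)C(=O)C([C@@H](CC(=O)O)c3ccccc3)=C3O[C@H](C)[C@@H](C)C(=O)C3=C2OCC)C1(C)C | intermediate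
39 | CNP0103716.3 (full name in step 23) | C=C(C)[C@@H]1C[C@H](C[C@@]2(CC=C(C)C)C(=O)C([C@@H](CC(=O)O)c3ccccc3)=C3O[C@H](C)[C@@H](C)C(=O)C3=C2O)C1(C)C | target

Total step count: 23.
Longest linear sequence: 14 (steps 1–4, 6, 7, 12, 17–23).

Steps most likely to fail

1. Step 12.
- What may go wrong: the vinylketene may be used up by unimolecular paths ([1,5]-H shift, addition to its own prenyl alkene) before it meets the ynol ether. The bulky alkenyl group may resist the inward rotation needed in the second ring opening. The prenyl group may migrate sigmatropically at the reaction temperature. Facial selectivity at C6 is expected to be poor.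
- Fallback (known chemistry): it sets out from 5 and comes back at 25; the ring is made aromatic first and the quaternary centre is added afterwards. Alkylation of dilithioacetate (from 6) with 5 would give 3-[(1S,3S)-2,2-dimethyl-3-(prop-1-en-2-yl)cyclobutyl]propanoic acid F1. Its acid chloride, Et3N and 10 would give 3-ethoxy-4-{[(1R,3S)-2,2-dimethyl-3-(prop-1-en-2-yl)cyclobutyl]methyl}cyclobut-2-en-1-one F2. The regular Danheiser benzannulation of F2 with 21 ends, because C6 still bears hydrogen, in 6-(cyclobutylmethyl)-5-ethoxy-8a-silyloxy-8-(arm)phenol F3. Alkylative dearomatisation of its lithium phenoxide with 7 in toluene, with C-alkylation at the alkyl-bearing ortho carbon C6, returns to 25. The C6 epimers are again separated.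

2. Step 17.
- What may go wrong: metalation may be incomplete or misdirected (benzylic C–H of the arm). The TIPS group may migrate from O8a to the carbanion or to the new alkoxide.
- Fallback: it sets out from 25 and comes back at 33; deprotonation is replaced by halogenation and halogen–metal exchange. Electrophilic iodination with NIS at low temperature, the α-iodination known for vinylogous esters, would give the C4a-iodo dienone F4. Iodine–magnesium exchange with i-PrMgCl·LiCl at −40 °C would give the C4a-magnesium chloride F5. This species is less basic, and its alkoxide is less prone to silyl transfer. Addition to 31 returns to 33.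

3. Step 20.
- What may go wrong: the activated carbinol may undergo β-elimination. The enol oxygen may be activated instead of the alcohol, which would lead to closure with retention. Either process erodes the configuration at C2.
- Fallback: it sets out from 25 (through 32) and comes back at 36; the ring is closed by conjugate addition instead of substitution. Quenching 32 with tigloyl chloride would give the C4a-tigloyl O8a-TIPS dienone F6. Fluoride would free the C4a-tigloyl C8a-enol F7. This enol closes by intramolecular oxa-Michael addition through O8a under a cinchona-alkaloid base, as known for o-hydroxyaryl tigloyl ketones. C3 is then equilibrated to trans and the diastereomers are separated to reach 36.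

Further compounds
F1 | step 12 | 3-[(1S,3S)-2,2-dimethyl-3-(prop-1-en-2-yl)cyclobutyl]propanoic acid | C=C(C)[C@@H]1C[C@H](CCC(=O)O)C1(C)C
F2 | step 12 | 3-ethoxy-4-{[(1R,3S)-2,2-dimethyl-3-(prop-1-en-2-yl)cyclobutyl]methyl}cyclobut-2-en-1-one | C=C(C)[C@@H]1C[C@H](CC2C(=O)C=C2OCC)C1(C)C
F3 | step 12 | 6-(cyclobutylmethyl)-5-ethoxy-8a-silyloxy-8-(arm)phenol | C=C(C)[C@@H]1C[C@H](Cc2c(O)c([C@@H](CC(OC)OC)c3ccccc3)c(O[Si](C(C)C)(C(C)C)C(C)C)cc2OCC)C1(C)C
F4 | step 17 | C4a-iodo dienone | C=C(C)[C@@H]1C[C@H](C[C@@]2(CC=C(C)C)C(=O)C([C@@H](CC(OC)OC)c3ccccc3)=C(O[Si](C(C)C)(C(C)C)C(C)C)C(I)=C2OCC)C1(C)C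
F5 | step 17 | C4a-magnesium chloride | C=C(C)[C@@H]1C[C@H](C[C@@]2(CC=C(C)C)C(=O)C([C@@H](CC(OC)OC)c3ccccc3)=C(O[Si](C(C)C)(C(C)C)C(C)C)C([Mg]Cl)=C2OCC)C1(C)C
F6 | step 20 | C4a-tigloyl O8a-TIPS dienone | C=C(C)[C@@H]1C[C@H](C[C@@]2(CC=C(C)C)C(=O)C([C@@H](CC(OC)OC)c3ccccc3)=C(O[Si](C(C)C)(C(C)C)C(C)C)C(C(=O)/C(C)=C/C)=C2OCC)C1(C)C
F7 | step 20 | C4a-tigloyl C8a-enol | C=C(C)[C@@H]1C[C@H](C[C@@]2(CC=C(C)C)C(=O)C([C@@H](CC(OC)OC)c3ccccc3)=C(O)C(C(=O)/C(C)=C/C)=C2OCC)C1(C)C
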